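**Assumption:** the target is an achiral flavone with no stereocentre and no stereogenic double bond, so "single enantiomer" is taken to mean the compound as drawn: 2-(3,5-dihydroxy-4-methoxyphenyl)-5,7-dihydroxy-6,8-dimethoxy-4H-chromen-4-one.

## Retrosynthetic overview

1. Target ⇐ hydrogenolysis of its 3',5'-di-O-benzyl ether; ring C (the pyranone) is the only ring formed, closed late by acid cyclodehydration of a 1,3-diketone with loss of the ring A MOM groups.
2. 1,3-Diketone ⇐ crossed Claisen condensation (new C(=O)–CH2 bond) between the enolate of a fully protected ring A acetophenone and a ring B methyl benzoate.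
3. Ring A acetophenone ⇐ phloroglucinol tris-MOM ether by three directed ortho-lithiations: two lithiation/borylation/oxidation/O-methylation cycles (the future 6- and 8-OMe), then acetylation with a Weinreb amide.
4. Ring B ester ⇐ methyl gallate by 4-O-methylation, then 3,5-di-O-benzylation.
5. Rings A and B come from commercial aromatics; the symmetry of ring A means either ortho oxygen gives the same flavone.

## Route

Step 1
Reactants: 1 phloroglucinol (benzene-1,3,5-triol, anhydrous)
Product: 2 1,3,5-tris(methoxymethoxy)benzene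
Conditions: NaH (3.6 equiv), MOMCl (3.6 equiv), DMF, 0 °C to rt
Reagents that add atoms: chloromethyl methyl ether, COCCl
Why: Williamson-type O-alkylation of the sodium phenoxides by the hard electrophile MOMCl gives the tris-acetal, which protects all three oxygens and provides strong ortho-directing groups for the lithiations that follow.

Step 2
Reactants: 2 1,3,5-tris(methoxymethoxy)benzene
Product: 5 2,4,6-tris(methoxymethoxy)phenol, via aryllithium 3 (not isolated), via lithium aryltrimethoxyborate 4 (not isolated)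
Conditions: n-BuLi (1.2 equiv), THF, 0 °C; B(OMe)3, −78 °C to rt; then 30% H2O2, aq. NaOH, 0 °C
Reagents that add atoms: hydrogen peroxide, OO (phenol oxygen of 5); n-butyllithium, [Li]CCCC (Li of 3 and 4); trimethyl borate, COB(OC)OC (B(OMe)3 of 4)
Why: Directed ortho-metalation at a ring carbon flanked by two OMOM groups, borylation and oxidative boron-to-oxygen aryl migration (boronate oxidation) install the new oxygen regiospecifically under conditions that leave the base-stable MOM acetals intact.

Step 3
Reactants: 5 2,4,6-tris(methoxymethoxy)phenol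
Product: 6 2-methoxy-1,3,5-tris(methoxymethoxy)benzene
Conditions: MeI (2 equiv), K2CO3, DMF, rt
Reagents that add atoms: iodomethane, CI
Why: Williamson ether synthesis (SN2 attack of the phenoxide on MeI) caps the only free hydroxyl as the first ring A methoxy group.

Step 4
Reactants: 6 2-methoxy-1,3,5-tris(methoxymethoxy)benzene
Product: 9 3-methoxy-2,4,6-tris(methoxymethoxy)phenol, via aryllithium 7 (not isolated), via lithium aryltrimethoxyborate 8 (not isolated)
Conditions: n-BuLi (1.2 equiv), THF, 0 °C; B(OMe)3, −78 °C to rt; then 30% H2O2, aq. NaOH, 0 °C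
Reagents that add atoms: hydrogen peroxide, OO (phenol oxygen of 9); n-butyllithium, [Li]CCCC (Li of 7 and 8); trimethyl borate, COB(OC)OC (B(OMe)3 of 8)
Why: The two remaining ring hydrogens are equivalent by symmetry and each lies between two OMOM groups, so the same directed ortho-metalation/borylation/oxidation sequence gives a single phenol.

Step 5
Reactants: 9 3-methoxy-2,4,6-tris(methoxymethoxy)phenol
Product: 10 2,4-dimethoxy-1,3,5-tris(methoxymethoxy)benzene
Conditions: MeI (2 equiv), K2CO3, DMF, rt
Reagents that add atoms: iodomethane, CI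
Why: Williamson ether synthesis installs the second ring A methoxy group and completes the alternating OMOM/OMe pattern.

Step 6
Reactants: 10 2,4-dimethoxy-1,3,5-tris(methoxymethoxy)benzene
Product: 13 1-[3,5-dimethoxy-2,4,6-tris(methoxymethoxy)phenyl]ethan-1-one, via aryllithium 11 (not isolated), via lithium hemiaminal adduct 12 (not isolated)
Conditions: n-BuLi (1.2 equiv), THF, 0 °C; MeC(O)N(OMe)Me (1.5 equiv), −78 to 0 °C; then H2O
Reagents that add atoms: N-methoxy-N-methylacetamide, CC(=O)N(C)OC (acetyl group of 13; all of its atoms are in 12); n-butyllithium, [Li]CCCC (Li of 11 and 12)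
Why: Directed ortho-metalation at the last ring hydrogen followed by a Weinreb ketone synthesis, in which the chelated tetrahedral adduct survives until work-up, gives the methyl ketone without over-addition.

Step 7
Reactants: 14 methyl gallate (methyl 3,4,5-trihydroxybenzoate)
Product: 15 methyl 3,5-dihydroxy-4-methoxybenzoate
Conditions: MeI (1.05 equiv), K2CO3 (1.0 equiv), DMF, rt; chromatography
Reagents that add atoms: iodomethane, CI
Why: The 4-OH, para to the ester, is the most acidic hydroxyl, so one equivalent of base and MeI gives mainly the 4-O-methyl ether by Williamson alkylation.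

Step 8
Reactants: 15 methyl 3,5-dihydroxy-4-methoxybenzoate
Product: 16 methyl 3,5-bis(benzyloxy)-4-methoxybenzoate
Conditions: BnBr (2.4 equiv), K2CO3, DMF, 60 °C
Reagents that add atoms: benzyl bromide, BrCc1ccccc1
Why: Exhaustive Williamson benzylation protects the two ring B phenols as ethers that survive the base and acid steps and are removed by hydrogenolysis at the end.

Step 9
Reactants: 13 1-[3,5-dimethoxy-2,4,6-tris(methoxymethoxy)phenyl]ethan-1-one; 16 methyl 3,5-bis(benzyloxy)-4-methoxybenzoate (1.2 equiv)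
Product: 17 1-[3,5-bis(benzyloxy)-4-methoxyphenyl]-3-[3,5-dimethoxy-2,4,6-tris(methoxymethoxy)phenyl]propane-1,3-dione
Conditions: NaH (3 equiv), THF, reflux; then cold 1 M HCl to pH 6
Reagents that add atoms: none
Why: Crossed Claisen condensation in which only ketone 13 can enolise, ester 16 cannot self-condense, and irreversible deprotonation of the 1,3-diketone by excess NaH drives the equilibrium to the product.

Step 10
Reactants: 17 1-[3,5-bis(benzyloxy)-4-methoxyphenyl]-3-[3,5-dimethoxy-2,4,6-tris(methoxymethoxy)phenyl]propane-1,3-dione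
Product: 19 2-[3,5-bis(benzyloxy)-4-methoxyphenyl]-5,7-dihydroxy-6,8-dimethoxy-4H-chromen-4-one, via trihydroxy diketone 18 (not isolated)
Conditions: conc. HCl, MeOH/THF, 60 °C
Reagents that add atoms: none
Why: Acid-catalysed acetal cleavage frees the three phenols, and one ortho-hydroxyl (both are equivalent by symmetry) adds to the distal carbonyl and dehydrates (cyclodehydration of an o-hydroxy-1,3-diketone) to the flavone, while benzyl ethers are stable to HCl in methanol.

Step 11
Reactants: 19 2-[3,5-bis(benzyloxy)-4-methoxyphenyl]-5,7-dihydroxy-6,8-dimethoxy-4H-chromen-4-one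
Product: 20 2-(3,5-dihydroxy-4-methoxyphenyl)-5,7-dihydroxy-6,8-dimethoxy-4H-chromen-4-one (target)
Conditions: H2 (1 atm), 10% Pd/C, THF/MeOH, rt, monitored by TLC
Reagents that add atoms: none
Why: Catalytic hydrogenolysis cleaves the two aryl benzyl ethers cleanly, whereas the C2–C3 double bond of the flavone (a vinylogous ester) is reduced much more slowly under these mild conditions.

## Compound list

1 | phloroglucinol (benzene-1,3,5-triol) | Oc1cc(O)cc(O)c1 | starting material
2 | 1,3,5-tris(methoxymethoxy)benzene | COCOc1cc(OCOC)cc(OCOC)c1 | intermediate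
3 | 2,4,6-tris(methoxymethoxy)phenyllithium | [Li]c1c(OCOC)cc(OCOC)cc1OCOC | intermediate
4 | lithium trimethoxy[2,4,6-tris(methoxymethoxy)phenyl]borate | [Li+].CO[B-](OC)(OC)c1c(OCOC)cc(OCOC)cc1OCOC | intermediate
5 | 2,4,6-tris(methoxymethoxy)phenol | Oc1c(OCOC)cc(OCOC)cc1OCOC | intermediate
6 | 2-methoxy-1,3,5-tris(methoxymethoxy)benzene | COc1c(OCOC)cc(OCOC)cc1OCOC | intermediate
7 | 3-methoxy-2,4,6-tris(methoxymethoxy)phenyllithium | [Li]c1c(OCOC)c(OC)c(OCOC)cc1OCOC | intermediate
8 | lithium trimethoxy[3-methoxy-2,4,6-tris(methoxymethoxy)phenyl]borate | [Li+].CO[B-](OC)(OC)c1c(OCOC)c(OC)c(OCOC)cc1OCOC | intermediate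
9 | 3-methoxy-2,4,6-tris(methoxymethoxy)phenol | Oc1c(OCOC)c(OC)c(OCOC)cc1OCOC | intermediate
10 | 2,4-dimethoxy-1,3,5-tris(methoxymethoxy)benzene | COc1c(OCOC)c(OC)c(OCOC)cc1OCOC | intermediate
11 | 3,5-dimethoxy-2,4,6-tris(methoxymethoxy)phenyllithium | [Li]c1c(OCOC)c(OC)c(OCOC)c(OC)c1OCOC | intermediate
12 | lithium 1-[3,5-dimethoxy-2,4,6-tris(methoxymethoxy)phenyl]-1-[methoxy(methyl)amino]ethan-1-olate (tetrahedral Weinreb adduct) | [Li+].CC([O-])(N(C)OC)c1c(OCOC)c(OC)c(OCOC)c(OC)c1OCOC | intermediate
13 | 1-[3,5-dimethoxy-2,4,6-tris(methoxymethoxy)phenyl]ethan-1-one | CC(=O)c1c(OCOC)c(OC)c(OCOC)c(OC)c1OCOC | intermediate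
14 | methyl gallate (methyl 3,4,5-trihydroxybenzoate) | COC(=O)c1cc(O)c(O)c(O)c1 | starting material
15 | methyl 3,5-dihydroxy-4-methoxybenzoate | COC(=O)c1cc(O)c(OC)c(O)c1 | intermediate
16 | methyl 3,5-bis(benzyloxy)-4-methoxybenzoate | COC(=O)c1cc(OCc2ccccc2)c(OC)c(OCc2ccccc2)c1 | intermediate
17 | 1-[3,5-bis(benzyloxy)-4-methoxyphenyl]-3-[3,5-dimethoxy-2,4,6-tris(methoxymethoxy)phenyl]propane-1,3-dione | COc1c(OCc2ccccc2)cc(cc1OCc1ccccc1)C(=O)CC(=O)c1c(OCOC)c(OC)c(OCOC)c(OC)c1OCOC | intermediate
18 | 1-[3,5-bis(benzyloxy)-4-methoxyphenyl]-3-(2,4,6-trihydroxy-3,5-dimethoxyphenyl)propane-1,3-dione | COc1c(OCc2ccccc2)cc(cc1OCc1ccccc1)C(=O)CC(=O)c1c(O)c(OC)c(O)c(OC)c1O | intermediate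
19 | 2-[3,5-bis(benzyloxy)-4-methoxyphenyl]-5,7-dihydroxy-6,8-dimethoxy-4H-chromen-4-one | COc1c(OCc2ccccc2)cc(cc1OCc1ccccc1)-c1cc(=O)c2c(O)c(OC)c(O)c(OC)c2o1 | intermediate
20 | 2-(3,5-dihydroxy-4-methoxyphenyl)-5,7-dihydroxy-6,8-dimethoxy-4H-chromen-4-one | COc1c(O)cc(-c2cc(=O)c3c(O)c(OC)c(O)c(OC)c3o2)cc1O | target

## Summary

Total step count: 11 steps.
Longest linear sequence: 9 steps (steps 1–6, then 9, 10 and 11, from phloroglucinol); the ring B branch is 2 steps (7 and 8).

## Steps most likely to fail, with fallbacks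

Step 6 (acylation of the hindered aryllithium; enolisation of the Weinreb amide may simply return 10). The fallback sets out from 10 and comes back to the route at 13. Arene 10 is lithiated as before to aryllithium 11, which is trapped with acetaldehyde at −78 °C to give the secondary benzylic alcohol 1-[3,5-dimethoxy-2,4,6-tris(methoxymethoxy)phenyl]ethan-1-ol F1 (racemic). Oxidation of this alcohol with Dess–Martin periodinane in CH2Cl2 buffered with NaHCO3 then gives ketone 13. This replaces the acyl substitution by a fast carbonyl addition followed by an alcohol oxidation.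

Step 7 (mono-methylation of methyl gallate may give mixtures of mono- and di-ethers). The fallback sets out from 14 and comes back at 15. Methyl gallate is peracetylated (Ac2O, pyridine) to methyl 3,4,5-triacetoxybenzoate F2. Heating F2 with MeI and K2CO3 in acetone selectively cleaves and methylates the most labile 4-acetate, giving methyl 3,5-diacetoxy-4-methoxybenzoate F3. Methanolysis of the two remaining acetates (K2CO3, MeOH, rt) gives 15. Here the selectivity comes from the differing lability of the acetates, not from phenol acidity under kinetic control.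

Step 9 (crossed Claisen condensation of a hindered ketone with an electron-rich ester). The fallback sets out from 16 and 13 and comes back at 19, using an aldol route:
- Ester 16 is reduced with LiAlH4 (THF, 0 °C) to [3,5-bis(benzyloxy)-4-methoxyphenyl]methanol F4, which is oxidised with MnO2 (CH2Cl2, rt) to 3,5-bis(benzyloxy)-4-methoxybenzaldehyde F5.
- Claisen–Schmidt condensation of this aldehyde with ketone 13 (KOH, EtOH, rt) gives (E)-3-[3,5-bis(benzyloxy)-4-methoxyphenyl]-1-[3,5-dimethoxy-2,4,6-tris(methoxymethoxy)phenyl]prop-2-en-1-one F6.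
- HCl in MeOH/THF at 60 °C removes the MOM groups to give (E)-3-[3,5-bis(benzyloxy)-4-methoxyphenyl]-1-(2,4,6-trihydroxy-3,5-dimethoxyphenyl)prop-2-en-1-one F7. This closes in the same pot (completed with NaOAc, EtOH, reflux) by intramolecular oxa-Michael addition to 2-[3,5-bis(benzyloxy)-4-methoxyphenyl]-5,7-dihydroxy-6,8-dimethoxychroman-4-one F8 (racemic).
- Dehydrogenation of the flavanone with I2 in DMSO at 120 °C gives flavone 19. Ring A is fully substituted and ring B carries no free phenol, so iodination is not a concern.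

## Further compounds

F1 | step 6 | 1-[3,5-dimethoxy-2,4,6-tris(methoxymethoxy)phenyl]ethan-1-ol (racemic) | CC(O)c1c(OCOC)c(OC)c(OCOC)c(OC)c1OCOC
F2 | step 7 | methyl 3,4,5-triacetoxybenzoate | COC(=O)c1cc(OC(C)=O)c(OC(C)=O)c(OC(C)=O)c1
F3 | step 7 | methyl 3,5-diacetoxy-4-methoxybenzoate | COC(=O)c1cc(OC(C)=O)c(OC)c(OC(C)=O)c1
F4 | step 9 | [3,5-bis(benzyloxy)-4-methoxyphenyl]methanol | COc1c(OCc2ccccc2)cc(CO)cc1OCc1ccccc1
F5 | step 9 | 3,5-bis(benzyloxy)-4-methoxybenzaldehyde | COc1c(OCc2ccccc2)cc(C=O)cc1OCc1ccccc1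
F6 | step 9 | (E)-3-[3,5-bis(benzyloxy)-4-methoxyphenyl]-1-[3,5-dimethoxy-2,4,6-tris(methoxymethoxy)phenyl]prop-2-en-1-one | COc1c(OCc2ccccc2)cc(/C=C/C(=O)c2c(OCOC)c(OC)c(OCOC)c(OC)c2OCOC)cc1OCc1ccccc1
F7 | step 9 | (E)-3-[3,5-bis(benzyloxy)-4-methoxyphenyl]-1-(2,4,6-trihydroxy-3,5-dimethoxyphenyl)prop-2-en-1-one | COc1c(OCc2ccccc2)cc(/C=C/C(=O)c2c(O)c(OC)c(O)c(OC)c2O)cc1OCc1ccccc1
F8 | step 9 | 2-[3,5-bis(benzyloxy)-4-methoxyphenyl]-5,7-dihydroxy-6,8-dimethoxychroman-4-one (racemic) | COc1c(OCc2ccccc2)cc(cc1OCc1ccccc1)C1CC(=O)c2c(O)c(OC)c(O)c(OC)c2O1
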